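**Retrosynthetic overview**

1. GA55 (29) ⇐ its 7-methyl ester 28 ⇐ keto diester 26 (C16 methylenation, desilylation with C19→C10 lactonisation) ⇐ cycloadduct 20 (loss of the C11 carbonyl and of one C6 ester).
2. 20 ⇐ 19 by an intramolecular (4+3) cycloaddition: the 2-silyloxyallyl cation C9–C11–C12, released from a C9/C10 spiro-epoxide, adds across C8 and C13 of a cyclopentadiene and closes ring B, ring C and the seven-membered ring C8–C9–C11–C12–C13–C16–C15 at once.
3. Enabling feature: ring D (C8, C14, C13, C16, C15) has C13–OH and C16 (=CH2, a masked ketone) at the oxidation level of a 1,2-bis(silyloxy)cyclopentadiene with C14 as its CH2; C9, the end of the C9–C11–C12 bridge, is bonded to the oxygen-bearing C10, so the future lactone oxygen serves as the epoxide leaving group.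
4. 19 ⇐ ring A ketone 16 (Darzens reaction with chloroacetone) ⇐ quinone monoketal 2 of methyl 5-methoxysalicylate: asymmetric malonate Michael addition (C5), methylation (C4), conjugate borylation (C1–O), chelation-controlled reduction (C3–O), cyclopentenone attached at C6; C6 stays a malonate (no stereocentre, no acidic H) until the end.
5. Ring order: A (from the arene) → D (attached as a cyclopentenone) → B and C together in the key step → lactone last.

Key step: step 13

Remark on the chemistry: gibberellane numbering (C1–C19) is used for all intermediates. The siloxy carbon of ring D (C13, and C16 in 14) in 14–18 is an epimer mixture and is written without configuration; it becomes sp2 in step 12. The epoxide CH (C9) in 18 and 19 is drawn as the expected major epimer (acetyl anti to the C5 side chain); its epimer is carried along because both ionise to the same cation.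

**Step 1**
Reactants: 1 methyl 2-hydroxy-5-methoxybenzoate
Product: 2 methyl 3,3-dimethoxy-6-oxocyclohexa-1,4-diene-1-carboxylate
Conditions: PhI(OAc)2, MeOH, 0 °C
Reagents that add atoms: methanol, CO
Why: Oxidative dearomatisation of a para-methoxyphenol to the quinone monoketal, which supplies the C3 ketone, the C19 ester on C4, an activated C4=C5 acceptor, a masked C10 ketone and a C1=C2 enone in one operation.

**Step 2**
Reactants: 2 quinone monoketal; 3 dimethyl malonate
Product: 4 Michael adduct, (R) at the new centre (future C5), enol form of the β-keto ester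
Conditions: quinine-derived tertiary amine–squaramide catalyst (5 mol %), toluene, −20 °C
Reagents that add atoms: none
Why: Enantioselective organocatalytic Michael addition of a malonate to a doubly activated cyclic enone (the squaramide binds the β-keto ester, the quinuclidine delivers the malonate), in which the catalyst sets C5 (its pseudo-enantiomer is available should the sense be opposite) and the keto ester alkene reacts in preference to the plain C1=C2 enone.

**Step 3**
Reactants: 4 Michael adduct
Product: 5 ring A enone with quaternary C4 (18-methyl β, 19-CO2Me α)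
Conditions: K2CO3 (1.0 equiv), MeI, acetone, 0 °C to rt
Reagents that add atoms: iodomethane, CI
Why: C-alkylation of the cyclic β-keto ester, which is several pKa units more acidic than the substituted malonate so that one equivalent of base enolises C4 only; MeI enters anti to the C5 malonyl group, and quaternisation also blocks aromatisation by loss of methanol.

**Step 4**
Reactants: 5 ring A enone
Product: 7 1β-hydroxy-3-ketone, via boronate 6 (not isolated)
Conditions: CuCl (10 mol %), Xantphos, NaOtBu (cat.), B2pin2, MeOH, THF, rt; then NaBO3·4H2O, THF–H2O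
Reagents that add atoms: bis(pinacolato)diboron, CC1(C)OB(OC1(C)C)B1OC(C)(C)C(C)(C)O1 (boron of 6); sodium perborate, [Na+].[O-]OB=O (oxygen of 7)
Why: Copper-catalysed conjugate borylation of the only enone followed by perborate oxidation with retention, in which boron adds to C1 trans to the C5 substituent (3,5-trans rule for cyclohexenones) and so gives the 1β-hydroxyl.

**Step 5**
Reactants: 7 1β-hydroxy-3-ketone
Product: 8 1β,3β-diol
Conditions: Et2BOMe, NaBH4, THF–MeOH, −78 °C
Reagents that add atoms: none
Why: Narasaka–Prasad reduction, in which the dialkylboron chelate of the C1 hydroxyl and the C3 ketone is attacked by external hydride on the face away from the chelate to give the cis-1,3-diol; the esters are inert at −78 °C.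

**Step 6**
Reactants: 8 1β,3β-diol
Product: 9 1,3-O-di-tert-butylsilylene malonate
Conditions: tBu2Si(OTf)2, 2,6-lutidine, CH2Cl2, 0 °C
Reagents that add atoms: di-tert-butylsilyl bis(trifluoromethanesulfonate), CC(C)(C)[Si](OS(=O)(=O)C(F)(F)F)(OS(=O)(=O)C(F)(F)F)C(C)(C)C
Why: Cyclic silylene protection of a cis-1,3-diol, which needs both oxygens axial and therefore locks ring A in the chair with the C4 ester axial (α) and the C5 side chain equatorial.

**Step 7**
Reactants: 10 cyclopentane-1,3-dione
Product: 11 3-chlorocyclopent-2-en-1-one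
Conditions: (COCl)2, DMF (cat.), CH2Cl2, 0 °C to rt
Reagents that add atoms: oxalyl chloride, O=C(Cl)C(=O)Cl
Why: Standard conversion of a cyclic 1,3-dione into its vinylogous acid chloride.

**Step 8**
Reactants: 9 silylene malonate; 11 3-chlorocyclopent-2-en-1-one
Product: 12 C6-quaternary malonate carrying the cyclopentenone (C8 = enone β-carbon)
Conditions: NaH, DMF, 0 °C; then 11, 0 to 40 °C
Reagents that add atoms: none
Why: Addition–elimination (vinylogous acyl substitution) of a malonate anion on a β-chloro enone, made irreversible by chloride loss; C6 becomes quaternary with two identical esters, so it carries neither a stereocentre nor an acidic hydrogen through the key step.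

**Step 9**
Reactants: 12 cyclopentenone malonate
Product: 15 α′-(tert-butyldimethylsilyloxy) enone (C13–OTBS), via dienol silyl ether 13 (not isolated), via silyloxy oxirane 14 (not isolated)
Conditions: LiN(SiMe3)2, THF, −78 °C; tBuMe2SiOTf; then dimethyldioxirane (acetone), −78 to 0 °C
Reagents that add atoms: tert-butyldimethylsilyl trifluoromethanesulfonate, CC(C)(C)[Si](C)(C)OS(=O)(=O)C(F)(F)F; dimethyldioxirane, CC1(C)OO1
Why: Rubottom oxidation: kinetic α′-deprotonation at C13, O-silylation to the cross-conjugated dienol ether, epoxidation of the enol ether bond and 1,4-silyl shift give the α′-silyloxy enone, whose C13 configuration is irrelevant because C13 becomes sp2 again in step 12.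

**Step 10**
Reactants: 15 α′-silyloxy enone ketal
Product: 16 C10 ketone
Conditions: PPTS, acetone–H2O, 60 °C
Reagents that add atoms: water, O
Why: Acid-catalysed hydrolysis of the dimethyl ketal, safe because the quaternary C4 rules out aromatisation and the silyl ethers tolerate PPTS.

**Step 11**
Reactants: 16 C10 ketone; 17 chloroacetone
Product: 18 spiro-epoxy methyl ketone (epoxide oxygen α at C10)
Conditions: 17, LiN(SiMe3)2, THF, −78 °C; then 16, −78 to 0 °C
Reagents that add atoms: none
Why: Darzens condensation of an α-chloro ketone enolate with a ketone, in which the axial C4 ester of the silylene-locked chair blocks the α face so that the C9–C10 bond forms equatorially (β) and the oxygen ends up axial (α); closure of the alkoxide on the α-keto chloride should outrun attack on the neopentyl C19 ester.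

**Step 12**
Reactants: 18 spiro-epoxy methyl ketone
Product: 19 epoxy enol silane with 1,2-bis(silyloxy)cyclopentadiene
Conditions: LiN(SiMe3)2 (2.5 equiv), Et3SiCl, THF, −78 °C; cold filtration through basic alumina, used at once
Reagents that add atoms: chlorotriethylsilane, CC[Si](Cl)(CC)CC
Why: Kinetic enolisation of the methyl ketone (C12) and of the cyclopentenone α′ position (C13) with in situ O-silylation, regiospecific because C4 and C6 are quaternary and the epoxide C–H is not acidic.

**Step 13**
Reactants: 19 epoxy enol silane with 1,2-bis(silyloxy)cyclopentadiene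
Product: 20 tetracyclic C11 ketone (C10–OSiEt3, C13–OTBS, C15=C16 silyl enol ether)
Conditions: Et3SiOTf (20 mol %), CH2Cl2, −78 °C; Et3N quench
Reagents that add atoms: none
Why: Et3SiOTf silylates the epoxide oxygen and the enol silane pushes out the C9–O bond (SN1-like, since backside attack by the tethered diene would be a 5-endo process) to give the 2-silyloxyallyl cation C9–C11–C12, across which the tethered 1,2-bis(silyloxy)cyclopentadiene adds in an asynchronous (4+3) event, C13 to C12 first and then C9 to C8, after which the C11 oxocarbenium ion returns its silyl group to triflate. The closest known reaction type is the silyl triflate-catalysed (4+3) cycloaddition of epoxy enol silanes with furans and cyclopentadienes, including tethered dienes. The second bond closes ring B as a 5-(enolexo)-exo-trig and ring C as a 6-(enolendo)-exo-trig addition of the C9 enol silane carbon to C8, the seven-membered ring C8–C9–C11–C12–C13–C16–C15 being the (4+3) ring with C14 as its bridge, whereas closure at C16 would be a disfavoured 5-(enolendo) mode. C9 is controlled by the cation conformation: the C10–O bond stays in the plane of the cation, syn to C11 (inside-alkoxy effect and allylic 1,3-strain), and C5 must point to the diene, which places H9 cis to H5 whichever C9 epimer of the epoxide was ionised. C8 and C13 are set together by the diene face, chosen by the extended arrangement in which the cation C11–OSiEt3 lies over the C14 methylene, away from the C16 and C13 silyloxy groups, and in which the C6–C8 and C9–C10 bonds are eclipsed as the cis-fused ring B requires. The step needs ionisation at C9 and not at the tertiary C10 (only the C9 cation is stabilised by the enol silane), the five-membered tether mode and the extended over the compact mode, and the geminal C6 esters help closure by the Thorpe–Ingold effect.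

**Step 14**
Reactants: 20 tetracyclic C11 ketone
Product: 21 C11 enol triflate (C11=C12)
Conditions: KN(SiMe3)2, PhNTf2, THF, −78 °C
Reagents that add atoms: N-phenylbis(trifluoromethanesulfonimide), O=S(=O)(N(c1ccccc1)S(=O)(=O)C(F)(F)F)C(F)(F)F
Why: Kinetic enol triflate formation at the only enolisable carbonyl (C16 is still masked as the silyl enol ether delivered by the cycloaddition), with deprotonation at C12 and not at the hindered C9–H.

**Step 15**
Reactants: 21 C11 enol triflate
Product: 23 C11=C12 alkene with free C16 ketone, via silyl enol ether 22 (not isolated)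
Conditions: Pd(OAc)2 (5 mol %), PPh3, HCO2H, Et3N, DMF, 60 °C; then K2CO3 (cat.), MeOH, 0 °C
Reagents that add atoms: none
Why: Formate reduction of an enol triflate by zerovalent palladium to the alkene, then methanolysis of the silyl enol ether to free the C16 ketone while the tertiary alkyl silyl ethers survive.

**Step 16**
Reactants: 23 C11=C12 alkene
Product: 24 saturated C16 ketone (C11 and C12 methylene)
Conditions: H2 (1 atm), 10% Pd/C, EtOAc, rt
Reagents that add atoms: none
Why: Heterogeneous hydrogenation of the only C=C bond, a disubstituted ring alkene, which completes removal of the C11 oxygen.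

**Step 17**
Reactants: 24 saturated C16 ketone
Product: 26 6β-mono ester, via 6-epi ester 25 (not isolated)
Conditions: LiCl, H2O, DMSO, 150 °C; then NaOMe (0.3 equiv), MeOH, 50 °C
Reagents that add atoms: none
Why: Krapcho demethoxycarbonylation of the malonate (chloride attacks a methyl group, then loss of CO2 and protonation) followed by methoxide equilibration to the more stable 6β ester (trans to C4 and to the C10 oxygen, cis to H5); the hindered C19 ester is not activated and stays.

**Step 18**
Reactants: 26 6β-mono ester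
Product: 27 16-methylene compound
Conditions: Ph3PCH3Br, KOtBu, THF, 0 to 50 °C
Reagents that add atoms: methyltriphenylphosphonium bromide, C[P+](c1ccccc1)(c1ccccc1)c1ccccc1.[Br-]
Why: Wittig methylenation of the α-silyloxy 16-ketone, the usual way to install C17 on a gibberellin 16-norketone; esters are inert to the ylide.

**Step 19**
Reactants: 27 16-methylene compound
Product: 28 GA55 methyl ester
Conditions: Bu4NF, THF, 0 °C to rt
Reagents that add atoms: none
Why: Fluoride cleaves the three silyl groups and the C10 alkoxide, 1,3-diaxial to the C4 ester on the α face, closes the 19,10-lactone by 5-exo-trig acyl substitution with loss of methoxide.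

**Step 20**
Reactants: 28 GA55 methyl ester
Product: 29 GA55
Conditions: n-PrSLi, HMPA, 0 °C to rt; dilute HCl work-up
Reagents that add atoms: none
Why: SN2 demethylation of the hindered 7-methyl ester by thiolate, which avoids aqueous base and with it lactone opening and retro-aldol epimerisation at C3.

**Compound list**

1 | methyl 2-hydroxy-5-methoxybenzoate | COC(=O)c1cc(OC)ccc1O | starting material
2 | methyl 3,3-dimethoxy-6-oxocyclohexa-1,4-diene-1-carboxylate | COC(=O)C1=CC(OC)(OC)C=CC1=O | intermediate
3 | dimethyl malonate | COC(=O)CC(=O)OC | starting material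
4 | dimethyl 2-[(1R)-3-hydroxy-6,6-dimethoxy-2-(methoxycarbonyl)cyclohexa-2,4-dien-1-yl]malonate (enol form; C5 set) | COC1(OC)C=CC(O)=C(C(=O)OC)[C@H]1C(C(=O)OC)C(=O)OC | intermediate
5 | ring A enone: C3 ketone, C1=C2, C10 dimethyl ketal, C4 with 18-methyl β and 19-CO2Me α, C5 with CH(CO2Me)2 α | COC1(OC)C=CC(=O)[C@@](C)(C(=O)OC)[C@H]1C(C(=O)OC)C(=O)OC | intermediate
6 | 1β-(pinacolboryl) 3-ketone | COC1(OC)[C@H](B2OC(C)(C)C(C)(C)O2)CC(=O)[C@@](C)(C(=O)OC)[C@H]1C(C(=O)OC)C(=O)OC | intermediate
7 | 1β-hydroxy 3-ketone | COC1(OC)[C@H](O)CC(=O)[C@@](C)(C(=O)OC)[C@H]1C(C(=O)OC)C(=O)OC | intermediate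
8 | 1β,3β-diol | COC1(OC)[C@H](O)C[C@H](O)[C@@](C)(C(=O)OC)[C@H]1C(C(=O)OC)C(=O)OC | intermediate
9 | 1β,3β-O-di-tert-butylsilylene malonate | COC1(OC)[C@H](O[Si]4(C(C)(C)C)C(C)(C)C)C[C@H](O4)[C@@](C)(C(=O)OC)[C@H]1C(C(=O)OC)C(=O)OC | intermediate
10 | cyclopentane-1,3-dione | O=C1CCC(=O)C1 | starting material
11 | 3-chlorocyclopent-2-en-1-one | O=C1CCC(Cl)=C1 | intermediate
12 | C6-quaternary malonate with 3-oxocyclopent-1-enyl group at C6 (ring D: C8=C15, C16 ketone) | COC1(OC)[C@H](O[Si]4(C(C)(C)C)C(C)(C)C)C[C@H](O4)[C@@](C)(C(=O)OC)[C@H]1C(C(=O)OC)(C(=O)OC)C2=CC(=O)CC2 | intermediate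
13 | ring D cross-conjugated dienol TBS ether (C8=C15, C16(OTBS)=C13) | COC1(OC)[C@H](O[Si]4(C(C)(C)C)C(C)(C)C)C[C@H](O4)[C@@](C)(C(=O)OC)[C@H]1C(C(=O)OC)(C(=O)OC)C2=CC(O[Si](C)(C)C(C)(C)C)=CC2 | intermediate
14 | C13–C16 silyloxy oxirane | COC1(OC)[C@H](O[Si]4(C(C)(C)C)C(C)(C)C)C[C@H](O4)[C@@](C)(C(=O)OC)[C@H]1C(C(=O)OC)(C(=O)OC)C2=CC3(O[Si](C)(C)C(C)(C)C)OC3C2 | intermediate
15 | C13-(TBS-oxy) cyclopentenone, C10 ketal (C13 epimers) | COC1(OC)[C@H](O[Si]4(C(C)(C)C)C(C)(C)C)C[C@H](O4)[C@@](C)(C(=O)OC)[C@H]1C(C(=O)OC)(C(=O)OC)C2=CC(=O)C(O[Si](C)(C)C(C)(C)C)C2 | intermediate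
16 | C10 ketone (C13 epimers) | O=C1[C@H](O[Si]4(C(C)(C)C)C(C)(C)C)C[C@H](O4)[C@@](C)(C(=O)OC)[C@H]1C(C(=O)OC)(C(=O)OC)C2=CC(=O)C(O[Si](C)(C)C(C)(C)C)C2 | intermediate
17 | chloroacetone | CC(=O)CCl | starting material
18 | C9/C10 spiro-epoxy methyl ketone, epoxide O α at C10, acetyl anti to the C5 side chain (C13 epimers) | CC(=O)[C@@H]1O[C@]12[C@H](O[Si]4(C(C)(C)C)C(C)(C)C)C[C@H](O4)[C@@](C)(C(=O)OC)[C@H]2C(C(=O)OC)(C(=O)OC)C3=CC(=O)C(O[Si](C)(C)C(C)(C)C)C3 | intermediate
19 | epoxy enol silane (C11(OSiEt3)=C12H2) with ring D as 1,2-bis(silyloxy)cyclopentadiene (C8=C15, C16(OSiEt3)=C13(OTBS)) | C=C(O[Si](CC)(CC)CC)[C@@H]1O[C@]12[C@H](O[Si]4(C(C)(C)C)C(C)(C)C)C[C@H](O4)[C@@](C)(C(=O)OC)[C@H]2C(C(=O)OC)(C(=O)OC)C3=CC(O[Si](CC)(CC)CC)=C(O[Si](C)(C)C(C)(C)C)C3 | intermediate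
20 | tetracyclic cycloadduct: C11 ketone, C10–OSiEt3 (α), C13–OTBS, C15=C16–OSiEt3, C6 gem-diester, 9β-H | CC[Si](CC)(CC)OC1=C[C@]23C[C@@]1(O[Si](C)(C)C(C)(C)C)CC(=O)[C@H]2[C@]1(O[Si](CC)(CC)CC)[C@H](O[Si]4(C(C)(C)C)C(C)(C)C)C[C@H](O4)[C@@](C)(C(=O)OC)[C@H]1C3(C(=O)OC)C(=O)OC | intermediate
21 | C11 enol triflate (C11=C12) | CC[Si](CC)(CC)OC1=C[C@]23C[C@@]1(O[Si](C)(C)C(C)(C)C)C=C(OS(=O)(=O)C(F)(F)F)[C@H]2[C@]1(O[Si](CC)(CC)CC)[C@H](O[Si]4(C(C)(C)C)C(C)(C)C)C[C@H](O4)[C@@](C)(C(=O)OC)[C@H]1C3(C(=O)OC)C(=O)OC | intermediate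
22 | C11=C12 alkene with C15=C16 silyl enol ether | CC[Si](CC)(CC)OC1=C[C@]23C[C@@]1(O[Si](C)(C)C(C)(C)C)C=C[C@H]2[C@]1(O[Si](CC)(CC)CC)[C@H](O[Si]4(C(C)(C)C)C(C)(C)C)C[C@H](O4)[C@@](C)(C(=O)OC)[C@H]1C3(C(=O)OC)C(=O)OC | intermediate
23 | C11=C12 alkene with C16 ketone | O=C1C[C@]23C[C@@]1(O[Si](C)(C)C(C)(C)C)C=C[C@H]2[C@]1(O[Si](CC)(CC)CC)[C@H](O[Si]4(C(C)(C)C)C(C)(C)C)C[C@H](O4)[C@@](C)(C(=O)OC)[C@H]1C3(C(=O)OC)C(=O)OC | intermediate
24 | saturated C16 ketone, C6 gem-diester | O=C1C[C@]23C[C@@]1(O[Si](C)(C)C(C)(C)C)CC[C@H]2[C@]1(O[Si](CC)(CC)CC)[C@H](O[Si]4(C(C)(C)C)C(C)(C)C)C[C@H](O4)[C@@](C)(C(=O)OC)[C@H]1C3(C(=O)OC)C(=O)OC | intermediate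
25 | 6α-mono ester (6-epi, kinetic) | O=C1C[C@]23C[C@@]1(O[Si](C)(C)C(C)(C)C)CC[C@H]2[C@]1(O[Si](CC)(CC)CC)[C@H](O[Si]4(C(C)(C)C)C(C)(C)C)C[C@H](O4)[C@@](C)(C(=O)OC)[C@H]1[C@H]3C(=O)OC | intermediate
26 | 6β-mono ester, C16 ketone | O=C1C[C@]23C[C@@]1(O[Si](C)(C)C(C)(C)C)CC[C@H]2[C@]1(O[Si](CC)(CC)CC)[C@H](O[Si]4(C(C)(C)C)C(C)(C)C)C[C@H](O4)[C@@](C)(C(=O)OC)[C@H]1[C@@H]3C(=O)OC | intermediate
27 | 16-methylene tris-silyl diester | C=C1C[C@]23C[C@@]1(O[Si](C)(C)C(C)(C)C)CC[C@H]2[C@]1(O[Si](CC)(CC)CC)[C@H](O[Si]4(C(C)(C)C)C(C)(C)C)C[C@H](O4)[C@@](C)(C(=O)OC)[C@H]1[C@@H]3C(=O)OC | intermediate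
28 | GA55 methyl ester | C=C1C[C@]23C[C@@]1(O)CC[C@H]2[C@@]12OC(=O)[C@@](C)([C@H]1[C@@H]3C(=O)OC)[C@@H](O)C[C@H]2O | intermediate
29 | GA55 | C=C1C[C@]23C[C@@]1(O)CC[C@H]2[C@@]12OC(=O)[C@@](C)([C@H]1[C@@H]3C(=O)O)[C@@H](O)C[C@H]2O | target

**Step count and risks**

Total step count: 20. Longest linear sequence: 19 steps (steps 1–6 and 8–20 from compound 1).

Steps most likely to fail:

1. Step 13. The silylated epoxide may undergo a 1,2-shift at the tertiary C10 instead of ionising at C9, the cation may be intercepted by a C6 ester carbonyl, or closure may run through the compact mode and give the C8/C13-epimeric bicycle. Fallback: separate epoxide opening from cation formation. Setting out from 19, Et3SiBr (CC[Si](Br)(CC)CC) in CH2Cl2 at −78 °C should open the vinyl epoxide in SN2′ fashion to the 2-silyloxyallyl bromide F1 (C12–Br, C9=C11 enol silane, C10–OSiEt3). Halide abstraction from F1 with AgBF4 in CH2Cl2–MeNO2 at −78 °C (the known cycloaddition of 2-silyloxyallyl halides with cyclopentadienes under monovalent silver) should then generate the same cation without an oxophilic Lewis acid at the epoxide and return to the route at 20. This fallback does not by itself correct a wrong diene face.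

2. Step 11. The chloro enolate may fail to add to the hindered, enolisable C10 ketone (retro-aldol, proton transfer), or the axial alkoxide may lactonise onto the C19 ester before it closes the epoxide. Fallback: a non-basic two-stage route. Setting out from 16, a Mukaiyama aldol addition of (Z)-1-chloro-2-(trimethylsilyloxy)prop-1-ene (CC(O[Si](C)(C)C)=CCl) with TiCl4 in CH2Cl2 at −78 °C should give the chlorohydrin F2 with the same equatorial C–C bond. Brief treatment of F2 with DBU should close the epoxide and return to the route at 18.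

3. Step 8. The hindered malonate anion next to C5 may be too slow in forming the quaternary C6, leaving decomposition of the chloro enone to compete. Fallback: conjugate addition followed by dehydrogenation. Setting out from 9, NaH then cyclopent-2-en-1-one (O=C1C=CCC1) with tBuMe2SiCl as trap should give the silyl enol ether F3. Saegusa–Ito oxidation of F3 with Pd(OAc)2 in MeCN should restore the C8=C15 enone and return to the route at 12.

Further compounds
F1 | step 13 | 2-silyloxyallyl bromide: C12–Br, C9=C11(OSiEt3), C10–OSiEt3, ring D bis(silyloxy)cyclopentadiene (C9=C11 geometry mixed) | BrCC(O[Si](CC)(CC)CC)=C[C@]1(O[Si](CC)(CC)CC)[C@H](O[Si]4(C(C)(C)C)C(C)(C)C)C[C@H](O4)[C@@](C)(C(=O)OC)[C@H]1C(C(=O)OC)(C(=O)OC)C3=CC(O[Si](CC)(CC)CC)=C(O[Si](C)(C)C(C)(C)C)C3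
F2 | step 11 | C10 hydroxy (α) C9 chloro methyl ketone (chlorohydrin; C9 and C13 epimers) | CC(=O)C(Cl)[C@]1(O)[C@H](O[Si]4(C(C)(C)C)C(C)(C)C)C[C@H](O4)[C@@](C)(C(=O)OC)[C@H]1C(C(=O)OC)(C(=O)OC)C2=CC(=O)C(O[Si](C)(C)C(C)(C)C)C2
F3 | step 8 | C6-quaternary malonate with 3-(TBS-oxy)cyclopent-2-enyl group (C8–H, C15=C16–OTBS; C8 epimers) | COC1(OC)[C@H](O[Si]4(C(C)(C)C)C(C)(C)C)C[C@H](O4)[C@@](C)(C(=O)OC)[C@H]1C(C(=O)OC)(C(=O)OC)C2C=C(O[Si](C)(C)C(C)(C)C)CC2
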